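## Analysis of the target

Target 25 is a 5,6,7,8-tetrahydrochromone: a 4-pyranone (ring A: O1, C2, C3, C4, C4a, C8a) fused across C4a=C8a to a saturated carbocycle (ring B: C4a, C5–C8, C8a), with a 2-(3-hydroxy-4-methoxyphenyl)ethyl chain on C2; this numbering is kept for every intermediate. Ring B carries four contiguous stereocentres, 5S, 6S, 7S and 8R: the hydroxyls on C5, C6 and C7 are all cis, and the chlorine on C8 is trans to the C7 hydroxyl. The C8 chloride is secondary and adjacent to C8a, the vinylogous α-position of the pyranone carbonyl, so it is open to SN2 exchange and, with the trans C7 hydroxyl, to epoxide closure under base; the C5 hydroxyl can ionise with help from O1; and ring B is only a few losses of water or HCl away from an aromatic chromone. The difficulty is to set four adjacent heteroatom-bearing centres on a ring that tends to aromatise, and to bring in chlorine with defined configuration at an activated carbon, with as few operations as possible on the finished ring. The route rests on the cis-5,6,7-triol beside C8–Cl: a C5=C6 alkene flanked by a free C7 hydroxyl should take both new hydroxyls on the face of that hydroxyl, so ring B can be closed at C5=C6, the one ring bond whose formation creates no stereocentre. What remains, C7–OH and C8–Cl on an open chain between two alkenes, is an erythro-diol problem with one inversion, and that diol is C3/C2 of D-lyxose (1). The C4a=C8a bond of ring A holds the two alkene-bearing arms cis, as a ring-closing metathesis requires.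

## Retrosynthetic reasoning

25 to 23. The C5–O and C6–O bonds are cut together, leading back to dihydrochromone 23 with a C5=C6 double bond. Both oxygens lie cis to the C7 hydroxyl, which is the face to which that hydroxyl steers a hydrogen-bond-accepting osmium oxidant; the C8 chlorine on the other face pushes the same way. Two stereocentres are thus set last by a group already present. The forward reaction must add only from the C7–OH face and must spare ring A and the chloride. The phenol is already free in 23, so the chlorotriol only has to be released from osmate ester 24 and never has to survive a deprotection.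

23 to 22. The C5=C6 bond is cut, giving diene 22, a 3-vinylpyranone whose C8a arm ends in a second vinyl group. This bond is chosen because closing it makes no stereocentre and because the two vinyl groups are held cis by C4a=C8a. Ring B is thereby reduced to an open-chain chlorohydrin. The forward closure must not disturb the activated chloride or start the loss of water or HCl towards the aromatic chromone.

22 to 18. The C8–Cl bond is cut. Diene 22 comes from bis-silyl ether 21, 21 from mesylate 20 by SN2 displacement, 20 from alcohol 19, and 19 from the erythro diol 18. Inversion at C8 turns the cis oxygen pattern of the diol into the trans chlorohydrin. A cyclic activation of both hydroxyls of 18 was set aside as the main line, because both carbinol carbons are activated (C8 by the pyranone, C7 by the vinyl group) and chloride could attack either. Capping the less hindered allylic C7 hydroxyl in 19 removes that ambiguity.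

18 to 15 and 16. The C4a–vinyl bond is cut. Diol 18 comes from acetonide 17, and 17 from 3-iodopyranone 15 and vinylstannane 16 by cross-coupling. The coupling is placed before the chloride is introduced, because an activated C8 chloride would not be safe under palladium catalysis.

15 to 8 and 13. Ring A is opened at C2–C3 and O1–C8a, giving acyl donor 13 and iodinated enaminone 8; their union is diketone 14. The forward closure is an addition–elimination of an enol oxygen at an enaminone carbon, which leaves no regiochemical choice: C3 is the acylated methyl carbon and keeps hydrogen, and C4a already carries iodine. An iodonium-induced closure of a preformed ynone was set aside, because the enol carbon C3 and the electron-rich arene would compete for the electrophile.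

8 to 5. The C4a–I and C8a–N bonds are removed to reveal ynone 6. A secondary amine adds to the alkyne carbon remote from the carbonyl, and enaminone 7 has a single nucleophilic carbon, the future C4a, so iodination is unambiguous and takes place before the arene and the second carbonyl arrive. Ynone 6 is cut between carbonyl and alkyne to terminal alkyne 5 and an acetyl donor.

5 to 1. Alkyne 5 comes from aldehyde 4 by one-carbon homologation. This is done at low temperature without an alkoxide medium, because a cis-dioxolane aldehyde epimerises easily. Aldehyde 4 comes from iodide 3 by reductive fragmentation, which turns C4/C5 of the sugar into the vinyl group and C1 into the aldehyde, and 3 comes from 1 through furanoside 2. C2 and C3 of 1 become C8 and C7 and are never touched until the chloride displacement.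

13 to 9. The acyl donor is cut back through acid 12 and cinnamate 11 to silyl-protected isovanillin 10 and isovanillin 9: a two-carbon olefination followed by one hydrogenation that also frees the acid. The phenol is silylated so that it can be released together with the C7 silyl ether under acidic fluoride just before ring closure.

## Alternatives that were turned down

Alternative 1: Ring B is cut at C7–C8, with C8 as the chloromethyl carbon on C8a and C7 as an aldehyde at the end of a C5/C6 bis-silyloxy chain on C4a (A1). In the forward step a non-chelating base removes a proton from the chloromethyl group, C8 adds to the aldehyde, and the alkoxide anti to chlorine closes the 7,8-epoxide, giving A2 with the epoxide cis to O5 and O6.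
- For it: one step makes a C–C bond, the ring and two stereocentres. Chloride opening of A2 at C8 is stronger than the chlorination used here, because in the ring C8 is the only activated carbon and no hydroxyl differentiation is needed.
- Against it: the facial outcome of the ring-closing aldol is not fixed by any strong element of A1. The α-silyloxy aldehyde can epimerise at C6 or lose the C5 silyloxy group by β-elimination under the base needed. A1 also needs its own asymmetric construction of C5 and C6.
- Comparison: the chosen route takes C7 and C8 from the chiral pool and makes ring B in a step that cannot fail stereochemically. The price is a protection and deprotection around the chlorination.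

Alternative 2: Ring B is cut at C4a–C5 and C8a–C8, as a Diels–Alder reaction across C4a=C8a. The Lewis-acid-chelated sulfinylpyranone A3 and silyloxydiene A4 combine, and the adduct loses the sulfinyl group as its sulfenic acid to give A5, with C5 set and a C6=C7 alkene.
- For it: it is clearly stronger on step economy up to the bicycle, which arises in one step from two simple partners. The chosen route needs a dozen steps to reach diene 22.
- Against it: A5 holds one of the four stereocentres. C8 is a methylene group, so the chloride would need a late, stereocontrolled C–H functionalisation beside a diol. A5 is a doubly allylic silyl ether that aromatises by loss of silanol, and the pyranone double bond is a reluctant dienophile.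
- Comparison: the chosen route is longer before ring closure but leaves only one oxidation afterwards, and C8–Cl is settled before the ring exists.

Alternative 3: Ring B is cut at C8–C8a. Aldehyde A6, in which a sugar-derived C5–C7 chain on C4a ends in the C8 aldehyde, is converted by a hydroperoxide with catalytic iodide into an acyl radical that adds to C8a; oxidation and loss of H8a give 8-ketone A7.
- For it: it is stronger on the triol, since all three oxygen stereocentres arrive intact from a sugar and no diastereoselective oxidation is needed.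
- Against it: the acyl radical is α-oxygenated and prone to lose carbon monoxide. The oxidising radical medium threatens the benzylic positions and the C5–H bond. A7 has an acidic H7 next to a β-oxygen and can eliminate towards a phenol. C8 would still have to be reduced and then substituted by chloride with inversion on the finished, fragile ring, and joining the chain to C4a creates C5 as a new stereocentre that needs its own control.
- Comparison: the chosen route joins the sugar fragment through an alkyne without creating a stereocentre and finishes with a single, well-understood directed dihydroxylation.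

Key step: step 17

Remark on the chemistry: compound 1 is written in its open-chain form and reacts through its furanose form.
Remark on the chemistry: the geometry drawn for the enaminone double bond in 7, 8 and 14 is the one expected for a tertiary enaminone; it is erased on ring closure and has no bearing on the route.
Abbreviation: TBS = tert-butyldimethylsilyl; TMEDA = N,N,N',N'-tetramethylethane-1,2-diamine.

Step 1
Reactants: 1 D-lyxose
Product: 2 methyl 2,3-O-isopropylidene-α-D-lyxofuranoside
Conditions: Me2C(OMe)2, acetone, MeOH, HCl (cat.), reflux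
Reagents that add atoms: 2,2-dimethoxypropane CC(C)(OC)OC; methanol CO
Why: Fischer glycosidation with acetalisation under thermodynamic control: the cis-2,3-diol of the furanose takes the isopropylidene group and the methyl glycoside settles trans to it; all stereocentres come from 1.

Step 2
Reactants: 2 methyl 2,3-O-isopropylidene-α-D-lyxofuranoside
Product: 3 methyl 5-deoxy-5-iodo-2,3-O-isopropylidene-α-D-lyxofuranoside
Conditions: I2, PPh3, imidazole, toluene, 70 °C
Reagents that add atoms: iodine II
Why: Garegg–Samuelsson iodination (Appel type) of the only free, primary hydroxyl; no stereocentre is involved.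

Step 3
Reactants: 3 methyl 5-deoxy-5-iodo-2,3-O-isopropylidene-α-D-lyxofuranoside
Product: 4 (4S,5S)-2,2-dimethyl-5-vinyl-1,3-dioxolane-4-carbaldehyde
Conditions: Zn (activated), THF/H2O 4:1, sonication, 40 °C
Reagents that add atoms: none
Why: Vasella fragmentation: zinc inserts into the C–I bond, the ring oxygen is expelled to form the vinyl group and the anomeric acetal collapses to the aldehyde; C2 and C3 of the sugar (later C8 and C7) are untouched, and the volatile aldehyde is used at once.

Step 4
Reactants: 4 (4S,5S)-2,2-dimethyl-5-vinyl-1,3-dioxolane-4-carbaldehyde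
Product: 5 (4R,5S)-4-ethynyl-2,2-dimethyl-5-vinyl-1,3-dioxolane
Conditions: Me3SiCHN2, LiN(i-Pr)2, THF, −78 °C; then 4, −78 °C → rt; aq. NH4Cl
Reagents that add atoms: trimethylsilyldiazomethane C[Si](C)(C)C=[N+]=[N-]
Why: Colvin rearrangement: the lithiated diazomethane adds to the aldehyde, Peterson elimination gives a diazoalkene, and loss of N2 with a 1,2-hydrogen shift gives the terminal alkyne. Addition at −78 °C is faster than enolisation, so the cis-dioxolane aldehyde should not epimerise as it could under carbonate in methanol; the descriptor at C4 changes only because the substituent priorities change.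

Step 5
Reactants: 5 (4R,5S)-4-ethynyl-2,2-dimethyl-5-vinyl-1,3-dioxolane
Product: 6 4-[(4R,5S)-2,2-dimethyl-5-vinyl-1,3-dioxolan-4-yl]but-3-yn-2-one
Conditions: n-BuLi, THF, −78 °C; then MeC(O)N(OMe)Me, −78 → 0 °C; aq. NH4Cl
Reagents that add atoms: N-methoxy-N-methylacetamide CC(=O)N(C)OC
Why: Weinreb ketone synthesis: the lithium acetylide adds once to the amide and the chelated tetrahedral intermediate gives the ynone only on work-up; the alkyne C–H is by far the most acidic site.

Step 6
Reactants: 6 4-[(4R,5S)-2,2-dimethyl-5-vinyl-1,3-dioxolan-4-yl]but-3-yn-2-one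
Product: 8 (Z)-4-[(4R,5S)-2,2-dimethyl-5-vinyl-1,3-dioxolan-4-yl]-3-iodo-4-(pyrrolidin-1-yl)but-3-en-2-one, via enaminone 7 (not isolated)
Conditions: pyrrolidine (1.0 equiv), CH2Cl2, 0 °C; then N-iodosuccinimide, 0 °C → rt
Reagents that add atoms: pyrrolidine C1CCNC1; N-iodosuccinimide O=C1CCC(=O)N1I
Why: Aza-Michael addition of the amine to the ynone gives enaminone 7, whose single nucleophilic carbon (the future C4a) is then iodinated by electrophilic α-halogenation. At this stage neither the future C3 nor the electron-rich arene is present to compete for the iodonium source.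

Step 7
Reactants: 9 isovanillin
Product: 10 3-(tert-butyldimethylsilyloxy)-4-methoxybenzaldehyde
Conditions: TBSCl, imidazole, DMF, rt
Reagents that add atoms: tert-butyldimethylsilyl chloride CC(C)(C)[Si](C)(C)Cl
Why: Standard silylation of a phenol; the aryl silyl ether survives the base, acid and palladium steps ahead and is removed together with the C7 silyl ether in step 16.

Step 8
Reactants: 10 3-(tert-butyldimethylsilyloxy)-4-methoxybenzaldehyde
Product: 11 benzyl (E)-3-[3-(tert-butyldimethylsilyloxy)-4-methoxyphenyl]prop-2-enoate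
Conditions: Ph3P=CHCO2Bn, toluene, 80 °C
Reagents that add atoms: benzyl (triphenylphosphoranylidene)acetate O=C(C=P(c1ccccc1)(c1ccccc1)c1ccccc1)OCc1ccccc1
Why: Wittig olefination with a stabilised ylide under neutral conditions; the alkene geometry is of no consequence because the double bond is hydrogenated next.

Step 9
Reactants: 11 benzyl (E)-3-[3-(tert-butyldimethylsilyloxy)-4-methoxyphenyl]prop-2-enoate
Product: 12 3-[3-(tert-butyldimethylsilyloxy)-4-methoxyphenyl]propanoic acid
Conditions: H2 (1 atm), Pd/C, EtOAc, rt
Reagents that add atoms: none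
Why: Heterogeneous hydrogenation saturates the alkene and hydrogenolyses the benzyl ester in one operation, so the acid is freed without a basic hydrolysis that could endanger the aryl silyl ether.

Step 10
Reactants: 12 3-[3-(tert-butyldimethylsilyloxy)-4-methoxyphenyl]propanoic acid
Product: 13 1-(1H-benzotriazol-1-yl)-3-[3-(tert-butyldimethylsilyloxy)-4-methoxyphenyl]propan-1-one
Conditions: 1H-benzotriazole, N,N'-dicyclohexylcarbodiimide, CH2Cl2, 0 °C → rt
Reagents that add atoms: 1H-benzotriazole c1ccc2[nH]nnc2c1
Why: Carbodiimide-mediated N-acylation gives an N-acylbenzotriazole, a neutral and isolable acyl donor of the kind used for C-acylation of ketone enolates.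

Step 11
Reactants: 8 (Z)-4-[(4R,5S)-2,2-dimethyl-5-vinyl-1,3-dioxolan-4-yl]-3-iodo-4-(pyrrolidin-1-yl)but-3-en-2-one; 13 1-(1H-benzotriazol-1-yl)-3-[3-(tert-butyldimethylsilyloxy)-4-methoxyphenyl]propan-1-one
Product: 15 6-{2-[3-(tert-butyldimethylsilyloxy)-4-methoxyphenyl]ethyl}-2-[(4S,5S)-2,2-dimethyl-5-vinyl-1,3-dioxolan-4-yl]-3-iodo-4H-pyran-4-one, via diketone 14 (not isolated)
Conditions: LiN(i-Pr)2 (2.1 equiv), THF, −78 °C; then 13, −78 → −30 °C; then CF3CO2H, CH2Cl2, −30 °C → rt
Reagents that add atoms: none
Why: Kinetic deprotonation of the methyl group of the vinylogous amide and Claisen-type C-acylation give diketone 14, the second equivalent of base taking up its acidic proton. On acidification the enol oxygen adds to the enaminone carbon and pyrrolidine is expelled (addition–elimination, the enaminone route to 4-pyranones), which places hydrogen on C3 and iodine on C4a without any regiochemical choice.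

Step 12
Reactants: 15 6-{2-[3-(tert-butyldimethylsilyloxy)-4-methoxyphenyl]ethyl}-2-[(4S,5S)-2,2-dimethyl-5-vinyl-1,3-dioxolan-4-yl]-3-iodo-4H-pyran-4-one; 16 tributyl(vinyl)stannane
Product: 17 6-{2-[3-(tert-butyldimethylsilyloxy)-4-methoxyphenyl]ethyl}-2-[(4S,5S)-2,2-dimethyl-5-vinyl-1,3-dioxolan-4-yl]-3-vinyl-4H-pyran-4-one
Conditions: Pd(PPh3)4 (5 mol %), CuI (10 mol %), DMF, 60 °C
Reagents that add atoms: none
Why: Stille coupling of the 3-iodopyranone, a vinylogous α-iodoenone, by zerovalent palladium with CuI to speed transmetallation; it is run before any chloride is present, and it puts in place the second alkene for the metathesis.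

Step 13
Reactants: 17 6-{2-[3-(tert-butyldimethylsilyloxy)-4-methoxyphenyl]ethyl}-2-[(4S,5S)-2,2-dimethyl-5-vinyl-1,3-dioxolan-4-yl]-3-vinyl-4H-pyran-4-one
Product: 18 6-{2-[3-(tert-butyldimethylsilyloxy)-4-methoxyphenyl]ethyl}-2-[(1S,2S)-1,2-dihydroxybut-3-en-1-yl]-3-vinyl-4H-pyran-4-one
Conditions: AcOH/H2O 4:1, 50 °C
Reagents that add atoms: none
Why: Acid-catalysed hydrolysis of the isopropylidene acetal; aqueous acetic acid leaves the aryl silyl ether and the pyranone untouched, and both carbinol centres keep their configuration.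

Step 14
Reactants: 18 6-{2-[3-(tert-butyldimethylsilyloxy)-4-methoxyphenyl]ethyl}-2-[(1S,2S)-1,2-dihydroxybut-3-en-1-yl]-3-vinyl-4H-pyran-4-one
Product: 19 2-[(1S,2S)-2-(tert-butyldimethylsilyloxy)-1-hydroxybut-3-en-1-yl]-6-{2-[3-(tert-butyldimethylsilyloxy)-4-methoxyphenyl]ethyl}-3-vinyl-4H-pyran-4-one
Conditions: TBSCl (1.05 equiv), imidazole, DMF, −20 → 0 °C
Reagents that add atoms: tert-butyldimethylsilyl chloride CC(C)(C)[Si](C)(C)Cl
Why: Site-selective monosilylation: the allylic C7 hydroxyl is less hindered and more nucleophilic than the C8 hydroxyl, which sits beside the 3-substituted, electron-poor pyranone. Any regioisomer should be separable and can be returned to 18 by desilylation.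

Step 15
Reactants: 19 2-[(1S,2S)-2-(tert-butyldimethylsilyloxy)-1-hydroxybut-3-en-1-yl]-6-{2-[3-(tert-butyldimethylsilyloxy)-4-methoxyphenyl]ethyl}-3-vinyl-4H-pyran-4-one
Product: 21 2-[(1R,2S)-2-(tert-butyldimethylsilyloxy)-1-chlorobut-3-en-1-yl]-6-{2-[3-(tert-butyldimethylsilyloxy)-4-methoxyphenyl]ethyl}-3-vinyl-4H-pyran-4-one, via mesylate 20 (not isolated)
Conditions: MsCl, 2,4,6-collidine, LiCl, DMF, 0 °C → rt
Reagents that add atoms: lithium chloride [Li+].[Cl-]; methanesulfonyl chloride CS(=O)(=O)Cl (its atoms reach 20 only)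
Why: Sulfonylation followed by SN2 displacement with chloride inverts C8 (1S to 1R), turning the erythro oxygen pattern into the trans chlorohydrin. The electron-poor pyranone disfavours ionisation at C8, so clean inversion is expected, and with C7 capped there is no second site for chloride.

Step 16
Reactants: 21 2-[(1R,2S)-2-(tert-butyldimethylsilyloxy)-1-chlorobut-3-en-1-yl]-6-{2-[3-(tert-butyldimethylsilyloxy)-4-methoxyphenyl]ethyl}-3-vinyl-4H-pyran-4-one
Product: 22 2-[(1R,2S)-1-chloro-2-hydroxybut-3-en-1-yl]-6-[2-(3-hydroxy-4-methoxyphenyl)ethyl]-3-vinyl-4H-pyran-4-one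
Conditions: HF·pyridine, pyridine, THF, 0 °C → rt
Reagents that add atoms: none
Why: Fluoride cleavage of both silyl ethers under mildly acidic conditions; no alkoxide is formed, so the trans chlorohydrin cannot close to the epoxide.

Step 17
Reactants: 22 2-[(1R,2S)-1-chloro-2-hydroxybut-3-en-1-yl]-6-[2-(3-hydroxy-4-methoxyphenyl)ethyl]-3-vinyl-4H-pyran-4-one
Product: 23 (7S,8R)-8-chloro-7-hydroxy-2-[2-(3-hydroxy-4-methoxyphenyl)ethyl]-7,8-dihydro-4H-chromen-4-one
Conditions: second-generation Grubbs catalyst RuCl2(=CHPh)(H2IMes)(PCy3) (10 mol %), 1,4-benzoquinone (10 mol %), CH2Cl2 (0.005 M), 40 °C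
Reagents that add atoms: none
Why: Ring-closing metathesis: the ruthenium benzylidene exchanges with the unhindered terminal vinyl group of the arm, the new alkylidene at C6 undergoes [2+2] addition with the 3-vinyl group, and retro-[2+2] of the metallacyclobutane forms C5=C6 with loss of ethene. The closest known reaction type is the closure of 1,7-dienes to cyclohexenes, in particular of ortho-vinyl aryl dienes to 1,2-dihydronaphthalene-type rings, with this catalyst. Ring B, a six-membered carbocycle, closes by joining the two alkene termini of a chain whose four linking atoms include the C4a=C8a bond, which holds both arms cis and close. No stereocentre is formed, and C7 and C8 are not involved. The step needs ring closure rather than cross-metathesis, which high dilution and the enforced proximity should secure, and initiation at the arm, which the hindered, conjugated 3-vinyl group leaves as the easier site. It also needs the absence of ruthenium hydride chemistry that would isomerise the allylic alcohol or trigger loss of water or HCl to the aromatic chromone; benzoquinone, neutral conditions and a moderate temperature serve this. Free phenol, secondary alcohol and alkyl chloride are tolerated by ruthenium alkylidenes.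

Step 18
Reactants: 23 (7S,8R)-8-chloro-7-hydroxy-2-[2-(3-hydroxy-4-methoxyphenyl)ethyl]-7,8-dihydro-4H-chromen-4-one
Product: 25 (5S,6S,7S,8R)-8-chloro-5,6,7-trihydroxy-2-[2-(3-hydroxy-4-methoxyphenyl)ethyl]-5,6,7,8-tetrahydro-4H-chromen-4-one, via osmate ester 24 (not isolated)
Conditions: OsO4 (1.1 equiv), TMEDA (1.1 equiv), CH2Cl2, −78 °C; then HCl, MeOH, 0 °C → rt
Reagents that add atoms: osmium tetroxide O=[Os](=O)(=O)=O; N,N,N',N'-tetramethylethane-1,2-diamine CN(C)CCN(C)C (its atoms reach 24 only)
Why: Hydrogen-bond-directed syn-dihydroxylation: the OsO4–TMEDA complex accepts a hydrogen bond from the C7 hydroxyl and adds suprafacially to C5=C6 from that face, which is also the face opposite the C8 chlorine, so C5 and C6 are set cis to each other and to C7–OH (5S,6S). Brief acidic methanolysis releases the triol from hexavalent osmium; the pyranone C2=C3 bond is a vinylogous ester and should not compete.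

Compound list

1 | D-lyxose | O=C[C@@H](O)[C@@H](O)[C@H](O)CO | starting material
2 | methyl 2,3-O-isopropylidene-α-D-lyxofuranoside | CO[C@@H]1[C@H]2OC(C)(C)O[C@H]2[C@@H](CO)O1 | intermediate
3 | methyl 5-deoxy-5-iodo-2,3-O-isopropylidene-α-D-lyxofuranoside | CO[C@@H]1[C@H]2OC(C)(C)O[C@H]2[C@@H](CI)O1 | intermediate
4 | (4S,5S)-2,2-dimethyl-5-vinyl-1,3-dioxolane-4-carbaldehyde | O=C[C@H]1OC(C)(C)O[C@H]1C=C | intermediate
5 | (4R,5S)-4-ethynyl-2,2-dimethyl-5-vinyl-1,3-dioxolane | C#C[C@H]1OC(C)(C)O[C@H]1C=C | intermediate
6 | 4-[(4R,5S)-2,2-dimethyl-5-vinyl-1,3-dioxolan-4-yl]but-3-yn-2-one | CC(=O)C#C[C@H]1OC(C)(C)O[C@H]1C=C | intermediate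
7 | (E)-4-[(4R,5S)-2,2-dimethyl-5-vinyl-1,3-dioxolan-4-yl]-4-(pyrrolidin-1-yl)but-3-en-2-one | CC(=O)/C=C(/N1CCCC1)[C@H]2OC(C)(C)O[C@H]2C=C | intermediate
8 | (Z)-4-[(4R,5S)-2,2-dimethyl-5-vinyl-1,3-dioxolan-4-yl]-3-iodo-4-(pyrrolidin-1-yl)but-3-en-2-one | CC(=O)/C(I)=C(/N1CCCC1)[C@H]2OC(C)(C)O[C@H]2C=C | intermediate
9 | isovanillin (3-hydroxy-4-methoxybenzaldehyde) | COc1ccc(C=O)cc1O | starting material
10 | 3-(tert-butyldimethylsilyloxy)-4-methoxybenzaldehyde | COc1ccc(C=O)cc1O[Si](C)(C)C(C)(C)C | intermediate
11 | benzyl (E)-3-[3-(tert-butyldimethylsilyloxy)-4-methoxyphenyl]prop-2-enoate | COc1ccc(/C=C/C(=O)OCc2ccccc2)cc1O[Si](C)(C)C(C)(C)C | intermediate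
12 | 3-[3-(tert-butyldimethylsilyloxy)-4-methoxyphenyl]propanoic acid | COc1ccc(CCC(=O)O)cc1O[Si](C)(C)C(C)(C)C | intermediate
13 | 1-(1H-benzotriazol-1-yl)-3-[3-(tert-butyldimethylsilyloxy)-4-methoxyphenyl]propan-1-one | COc1ccc(CCC(=O)n2nnc3ccccc32)cc1O[Si](C)(C)C(C)(C)C | intermediate
14 | (Z)-7-[(4R,5S)-2,2-dimethyl-5-vinyl-1,3-dioxolan-4-yl]-6-iodo-1-[3-(tert-butyldimethylsilyloxy)-4-methoxyphenyl]-7-(pyrrolidin-1-yl)hept-6-ene-3,5-dione | COc1ccc(CCC(=O)CC(=O)/C(I)=C(/N2CCCC2)[C@H]3OC(C)(C)O[C@H]3C=C)cc1O[Si](C)(C)C(C)(C)C | intermediate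
15 | 6-{2-[3-(tert-butyldimethylsilyloxy)-4-methoxyphenyl]ethyl}-2-[(4S,5S)-2,2-dimethyl-5-vinyl-1,3-dioxolan-4-yl]-3-iodo-4H-pyran-4-one | COc1ccc(CCc2cc(=O)c(I)c(o2)[C@H]3OC(C)(C)O[C@H]3C=C)cc1O[Si](C)(C)C(C)(C)C | intermediate
16 | tributyl(vinyl)stannane | C=C[Sn](CCCC)(CCCC)CCCC | starting material
17 | 6-{2-[3-(tert-butyldimethylsilyloxy)-4-methoxyphenyl]ethyl}-2-[(4S,5S)-2,2-dimethyl-5-vinyl-1,3-dioxolan-4-yl]-3-vinyl-4H-pyran-4-one | COc1ccc(CCc2cc(=O)c(C=C)c(o2)[C@H]3OC(C)(C)O[C@H]3C=C)cc1O[Si](C)(C)C(C)(C)C | intermediate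
18 | 6-{2-[3-(tert-butyldimethylsilyloxy)-4-methoxyphenyl]ethyl}-2-[(1S,2S)-1,2-dihydroxybut-3-en-1-yl]-3-vinyl-4H-pyran-4-one | COc1ccc(CCc2cc(=O)c(C=C)c(o2)[C@@H](O)[C@@H](O)C=C)cc1O[Si](C)(C)C(C)(C)C | intermediate
19 | 2-[(1S,2S)-2-(tert-butyldimethylsilyloxy)-1-hydroxybut-3-en-1-yl]-6-{2-[3-(tert-butyldimethylsilyloxy)-4-methoxyphenyl]ethyl}-3-vinyl-4H-pyran-4-one | COc1ccc(CCc2cc(=O)c(C=C)c(o2)[C@@H](O)[C@@H](O[Si](C)(C)C(C)(C)C)C=C)cc1O[Si](C)(C)C(C)(C)C | intermediate
20 | (1S,2S)-2-(tert-butyldimethylsilyloxy)-1-(6-{2-[3-(tert-butyldimethylsilyloxy)-4-methoxyphenyl]ethyl}-4-oxo-3-vinyl-4H-pyran-2-yl)but-3-en-1-yl methanesulfonate | COc1ccc(CCc2cc(=O)c(C=C)c(o2)[C@@H](OS(C)(=O)=O)[C@@H](O[Si](C)(C)C(C)(C)C)C=C)cc1O[Si](C)(C)C(C)(C)C | intermediate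
21 | 2-[(1R,2S)-2-(tert-butyldimethylsilyloxy)-1-chlorobut-3-en-1-yl]-6-{2-[3-(tert-butyldimethylsilyloxy)-4-methoxyphenyl]ethyl}-3-vinyl-4H-pyran-4-one | COc1ccc(CCc2cc(=O)c(C=C)c(o2)[C@H](Cl)[C@@H](O[Si](C)(C)C(C)(C)C)C=C)cc1O[Si](C)(C)C(C)(C)C | intermediate
22 | 2-[(1R,2S)-1-chloro-2-hydroxybut-3-en-1-yl]-6-[2-(3-hydroxy-4-methoxyphenyl)ethyl]-3-vinyl-4H-pyran-4-one | COc1ccc(CCc2cc(=O)c(C=C)c(o2)[C@H](Cl)[C@@H](O)C=C)cc1O | intermediate
23 | (7S,8R)-8-chloro-7-hydroxy-2-[2-(3-hydroxy-4-methoxyphenyl)ethyl]-7,8-dihydro-4H-chromen-4-one | COc1ccc(CCc2cc(=O)c3c(o2)[C@H](Cl)[C@@H](O)C=C3)cc1O | intermediate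
24 | TMEDA-ligated 5,6-glycolate of hexavalent osmium (osmate ester) derived from 23, osmium on the face of the C7 hydroxyl, ring B configured as in 25 | COc1ccc(CCc2cc(=O)c3c(o2)[C@H](Cl)[C@@H](O)[C@H]4O[Os-2]5(=O)(=O)([N+](C)(C)CC[N+]5(C)C)O[C@@H]34)cc1O | intermediate
25 | (5S,6S,7S,8R)-8-chloro-5,6,7-trihydroxy-2-[2-(3-hydroxy-4-methoxyphenyl)ethyl]-5,6,7,8-tetrahydro-4H-chromen-4-one | COc1ccc(CCc2cc(=O)c3c(o2)[C@H](Cl)[C@@H](O)[C@@H](O)[C@H]3O)cc1O | target

Total step count: 18. Longest linear sequence: 14 steps (steps 1–6 and 11–18 from D-lyxose); the side chain takes steps 7–10.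

Steps least certain to work

Step 17 (key step). Ruthenium hydride arising from the catalyst may isomerise the free allylic alcohol or start loss of water or HCl from the new cyclohexadiene towards the aromatic chromone, and the arm may dimerise by cross-metathesis before the hindered 3-vinyl group is engaged. The fallback closes the ring before the hydroxyls are freed. It sets out from 21: metathesis of the bis-silyl ether under the same catalyst should give (7S,8R)-7-(tert-butyldimethylsilyloxy)-8-chloro-2-{2-[3-(tert-butyldimethylsilyloxy)-4-methoxyphenyl]ethyl}-7,8-dihydro-4H-chromen-4-one F1, in which no free alcohol can feed hydride chemistry. Buffered HF·pyridine then removes both silyl groups, and the sequence comes back to the route at 23.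

Step 11. The acidic diketone quenches unreacted enolate, the excess amide base can consume the acyl donor, and long exposure to base invites deprotonation at C8 with loss of configuration or β-elimination of the acetonide oxygen. The fallback replaces the Claisen acylation by aldol addition and oxidation, and sets out from 12 and 8. Acid 12 is reduced with BH3·SMe2 to 3-[3-(tert-butyldimethylsilyloxy)-4-methoxyphenyl]propan-1-ol F2 and oxidised with Dess–Martin periodinane to 3-[3-(tert-butyldimethylsilyloxy)-4-methoxyphenyl]propanal F3. The enolate of 8 (one equivalent of LiN(i-Pr)2, −78 °C) adds to F3 within minutes to give the β-hydroxy ketone (Z)-7-[(4R,5S)-2,2-dimethyl-5-vinyl-1,3-dioxolan-4-yl]-3-hydroxy-6-iodo-1-[3-(tert-butyldimethylsilyloxy)-4-methoxyphenyl]-7-(pyrrolidin-1-yl)hept-6-en-5-one F4 as a mixture of carbinol epimers, which does not matter. Dess–Martin oxidation of F4 comes back to the route at diketone 14, which is cyclised with CF3CO2H as in step 11.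

Step 14. Site selectivity between the two secondary hydroxyls may be poor, or the silyl group may migrate, because the steric and electronic difference between C7–OH and C8–OH is moderate. The fallback differentiates the hydroxyls one stage earlier, where the large iodine on C4a shields the C8 hydroxyl more strongly. It sets out from 15: aqueous acetic acid gives 6-{2-[3-(tert-butyldimethylsilyloxy)-4-methoxyphenyl]ethyl}-2-[(1S,2S)-1,2-dihydroxybut-3-en-1-yl]-3-iodo-4H-pyran-4-one F5. Monosilylation then gives 2-[(1S,2S)-2-(tert-butyldimethylsilyloxy)-1-hydroxybut-3-en-1-yl]-6-{2-[3-(tert-butyldimethylsilyloxy)-4-methoxyphenyl]ethyl}-3-iodo-4H-pyran-4-one F6, and Stille coupling of F6 with 16 comes back to the route at 19.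

Step 15. Substitution at C8, which is flanked by the silyloxy-bearing C7 and the substituted pyranone, may be slow, so that elimination competes, and free chloride may erode the configuration at C8 by degenerate exchange once the product has formed. The fallback uses a strained cyclic electrophile that reacts at low temperature, and sets out from 18. SOCl2 and Et3N give the cyclic sulfite 6-{2-[3-(tert-butyldimethylsilyloxy)-4-methoxyphenyl]ethyl}-2-[(4S,5S)-2-oxido-5-vinyl-1,3,2-dioxathiolan-4-yl]-3-vinyl-4H-pyran-4-one F7. Brief oxidation with catalytic RuCl3 and NaIO4 at 0 °C gives the cyclic sulfate 6-{2-[3-(tert-butyldimethylsilyloxy)-4-methoxyphenyl]ethyl}-2-[(4S,5S)-2,2-dioxido-5-vinyl-1,3,2-dioxathiolan-4-yl]-3-vinyl-4H-pyran-4-one F8. LiCl in THF/DMF at 0 °C should open F8 at the pyranone-activated C8 with inversion to the lithium sulfate monoester of the chlorohydrin F9, and dilute H2SO4 in wet THF hydrolyses F9 to 2-[(1R,2S)-1-chloro-2-hydroxybut-3-en-1-yl]-6-{2-[3-(tert-butyldimethylsilyloxy)-4-methoxyphenyl]ethyl}-3-vinyl-4H-pyran-4-one F10. HF·pyridine then frees the phenol, and the sequence comes back to the route at 22. The price is that the allylic C7 may compete for chloride.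

Step 18. The free phenol may tie up the osmium–diamine reagent by hydrogen bonding or lower the solubility at −78 °C, which would erode the hydroxyl-directed facial control, and acidic release may cause solvolysis at C5. The fallback keeps the phenol silylated to the very end, and sets out from 21. Ring closure as in the fallback to step 17 gives the bis-silyl dihydrochromone F1. Buffered HF·pyridine at 0 °C, under which the alkyl silyl ether is cleaved ahead of the aryl one, gives (7S,8R)-2-{2-[3-(tert-butyldimethylsilyloxy)-4-methoxyphenyl]ethyl}-8-chloro-7-hydroxy-7,8-dihydro-4H-chromen-4-one F11. OsO4 and TMEDA give the osmate ester of F11, F12, and brief methanolic HCl releases the aryl silyl ether of the target, F13. KHF2 in MeOH at room temperature, which is selective for aryl silyl ethers, comes back to the route at 25.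

Further compounds

F1 | step 17 | (7S,8R)-7-(tert-butyldimethylsilyloxy)-8-chloro-2-{2-[3-(tert-butyldimethylsilyloxy)-4-methoxyphenyl]ethyl}-7,8-dihydro-4H-chromen-4-one | COc1ccc(CCc2cc(=O)c3c(o2)[C@H](Cl)[C@@H](O[Si](C)(C)C(C)(C)C)C=C3)cc1O[Si](C)(C)C(C)(C)C
F2 | step 11 | 3-[3-(tert-butyldimethylsilyloxy)-4-methoxyphenyl]propan-1-ol | COc1ccc(CCCO)cc1O[Si](C)(C)C(C)(C)C
F3 | step 11 | 3-[3-(tert-butyldimethylsilyloxy)-4-methoxyphenyl]propanal | COc1ccc(CCC=O)cc1O[Si](C)(C)C(C)(C)C
F4 | step 11 | (Z)-7-[(4R,5S)-2,2-dimethyl-5-vinyl-1,3-dioxolan-4-yl]-3-hydroxy-6-iodo-1-[3-(tert-butyldimethylsilyloxy)-4-methoxyphenyl]-7-(pyrrolidin-1-yl)hept-6-en-5-one, both epimers at C3 | COc1ccc(CCC(O)CC(=O)/C(I)=C(/N2CCCC2)[C@H]3OC(C)(C)O[C@H]3C=C)cc1O[Si](C)(C)C(C)(C)C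
F5 | step 14 | 6-{2-[3-(tert-butyldimethylsilyloxy)-4-methoxyphenyl]ethyl}-2-[(1S,2S)-1,2-dihydroxybut-3-en-1-yl]-3-iodo-4H-pyran-4-one | COc1ccc(CCc2cc(=O)c(I)c(o2)[C@@H](O)[C@@H](O)C=C)cc1O[Si](C)(C)C(C)(C)C
F6 | step 14 | 2-[(1S,2S)-2-(tert-butyldimethylsilyloxy)-1-hydroxybut-3-en-1-yl]-6-{2-[3-(tert-butyldimethylsilyloxy)-4-methoxyphenyl]ethyl}-3-iodo-4H-pyran-4-one | COc1ccc(CCc2cc(=O)c(I)c(o2)[C@@H](O)[C@@H](O[Si](C)(C)C(C)(C)C)C=C)cc1O[Si](C)(C)C(C)(C)C
F7 | step 15 | 6-{2-[3-(tert-butyldimethylsilyloxy)-4-methoxyphenyl]ethyl}-2-[(4S,5S)-2-oxido-5-vinyl-1,3,2-dioxathiolan-4-yl]-3-vinyl-4H-pyran-4-one (cyclic sulfite, both configurations at sulfur) | COc1ccc(CCc2cc(=O)c(C=C)c(o2)[C@H]3OS(=O)O[C@H]3C=C)cc1O[Si](C)(C)C(C)(C)C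
F8 | step 15 | 6-{2-[3-(tert-butyldimethylsilyloxy)-4-methoxyphenyl]ethyl}-2-[(4S,5S)-2,2-dioxido-5-vinyl-1,3,2-dioxathiolan-4-yl]-3-vinyl-4H-pyran-4-one (cyclic sulfate) | COc1ccc(CCc2cc(=O)c(C=C)c(o2)[C@H]3OS(=O)(=O)O[C@H]3C=C)cc1O[Si](C)(C)C(C)(C)C
F9 | step 15 | lithium (1R,2S)-1-chloro-1-(6-{2-[3-(tert-butyldimethylsilyloxy)-4-methoxyphenyl]ethyl}-4-oxo-3-vinyl-4H-pyran-2-yl)but-3-en-2-yl sulfate | COc1ccc(CCc2cc(=O)c(C=C)c(o2)[C@H](Cl)[C@@H](OS(=O)(=O)[O-])C=C)cc1O[Si](C)(C)C(C)(C)C.[Li+]
F10 | step 15 | 2-[(1R,2S)-1-chloro-2-hydroxybut-3-en-1-yl]-6-{2-[3-(tert-butyldimethylsilyloxy)-4-methoxyphenyl]ethyl}-3-vinyl-4H-pyran-4-one | COc1ccc(CCc2cc(=O)c(C=C)c(o2)[C@H](Cl)[C@@H](O)C=C)cc1O[Si](C)(C)C(C)(C)C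
F11 | step 18 | (7S,8R)-2-{2-[3-(tert-butyldimethylsilyloxy)-4-methoxyphenyl]ethyl}-8-chloro-7-hydroxy-7,8-dihydro-4H-chromen-4-one | COc1ccc(CCc2cc(=O)c3c(o2)[C@H](Cl)[C@@H](O)C=C3)cc1O[Si](C)(C)C(C)(C)C
F12 | step 18 | TMEDA-ligated 5,6-glycolate of hexavalent osmium (osmate ester) derived from F11, osmium on the face of the C7 hydroxyl | COc1ccc(CCc2cc(=O)c3c(o2)[C@H](Cl)[C@@H](O)[C@H]4O[Os-2]5(=O)(=O)([N+](C)(C)CC[N+]5(C)C)O[C@@H]34)cc1O[Si](C)(C)C(C)(C)C
F13 | step 18 | (5S,6S,7S,8R)-2-{2-[3-(tert-butyldimethylsilyloxy)-4-methoxyphenyl]ethyl}-8-chloro-5,6,7-trihydroxy-5,6,7,8-tetrahydro-4H-chromen-4-one | COc1ccc(CCc2cc(=O)c3c(o2)[C@H](Cl)[C@@H](O)[C@@H](O)[C@H]3O)cc1O[Si](C)(C)C(C)(C)C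
A1 | alternative 1 | 2-(chloromethyl)-6-{2-[4-methoxy-3-(methoxymethoxy)phenyl]ethyl}-4H-pyran-4-one bearing on C3 a 1,2-bis(tert-butyldimethylsilyloxy)-3-oxopropyl chain, C5 and C6 configured as in A2 | COc1ccc(CCc2cc(=O)c([C@H](O[Si](C)(C)C(C)(C)C)[C@H](O[Si](C)(C)C(C)(C)C)C=O)c(CCl)o2)cc1OCOC
A2 | alternative 1 | 7,8-epoxy-5,6-bis(tert-butyldimethylsilyloxy)-2-{2-[4-methoxy-3-(methoxymethoxy)phenyl]ethyl}-5,6,7,8-tetrahydro-4H-chromen-4-one, epoxide cis to both silyloxy groups | COc1ccc(CCc2cc(=O)c3c(o2)[C@H]4O[C@H]4[C@@H](O[Si](C)(C)C(C)(C)C)[C@H]3O[Si](C)(C)C(C)(C)C)cc1OCOC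
A3 | alternative 2 | 6-{2-[4-methoxy-3-(methoxymethoxy)phenyl]ethyl}-3-[(S)-p-tolylsulfinyl]-4H-pyran-4-one | COc1ccc(CCc2cc(=O)c(co2)[S@@](=O)c3ccc(C)cc3)cc1OCOC
A4 | alternative 2 | (E)-1-(trimethylsilyloxy)buta-1,3-diene | C=C/C=C/O[Si](C)(C)C
A5 | alternative 2 | 2-{2-[4-methoxy-3-(methoxymethoxy)phenyl]ethyl}-5-(trimethylsilyloxy)-5,8-dihydro-4H-chromen-4-one with C6=C7, C5 as drawn | COc1ccc(CCc2cc(=O)c3c(o2)CC=C[C@H]3O[Si](C)(C)C)cc1OCOC
A6 | alternative 3 | 6-{2-[4-methoxy-3-(methoxymethoxy)phenyl]ethyl}-4H-pyran-4-one bearing on C3 a (tert-butyldimethylsilyloxy)methine carbon (C5) joined to a 2,2-dimethyl-1,3-dioxolane-4-carbaldehyde (C6 and C7 acetonide, C8 aldehyde), configured as in A7 | COc1ccc(CCc2cc(=O)c(co2)[C@H](O[Si](C)(C)C(C)(C)C)[C@@H]3OC(C)(C)O[C@@H]3C=O)cc1OCOC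
A7 | alternative 3 | 5-(tert-butyldimethylsilyloxy)-6,7-O-isopropylidene-2-{2-[4-methoxy-3-(methoxymethoxy)phenyl]ethyl}-8-oxo-5,6,7,8-tetrahydro-4H-chromen-4-one, all three oxygens cis | COc1ccc(CCc2cc(=O)c3c(o2)C(=O)[C@H]4OC(C)(C)O[C@H]4[C@H]3O[Si](C)(C)C(C)(C)C)cc1OCOC
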